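**Plan**

- Labdane numbering is used for the terpenoid part (ring A = C1–C5, C10; ring B = C5–C10; C17 = methylene carbon on C8; C11 = benzylic CH2). Retrosynthetic cuts, in order: the benzo ring of the naphthoquinone (Diels–Alder of a C9 (E)-3-methylpentadienyl chain with 2-methoxy-3-methylbenzoquinone), C9–C11 (enolate alkylation), C6–C7 (ring B), C9–C10 (conjugate allylation), ring A (Diels–Alder).
- Enabling feature: the methylene-bearing carbon C8 of ring B lies 1,3 to C6 across C7. With C8 as a methyl ketone and C6 as an aldehyde on the ring-fusion carbon C5, ring B closes by aldol condensation. The C8 carbonyl then blocks C7, directs alkylation and equilibration at C9, and becomes the methylene.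
- Forward order: ring A → C10 quaternary centre → ring B (C6–C7) → C9 side chain → C8 methylene → naphthoquinone ring.
- Stereochemistry: C4/C5 trans from the (E)-dienophile in a catalytic enantioselective Diels–Alder reaction; C10 by 1,4-addition anti to the C5 substituent; C9 by equilibration next to the C8 ketone.

Key step: step 10

Assumption: the oxazaborolidinium catalyst of step 4 is used as the enantiomer that furnishes 7 as drawn.

**Route**

Step 1
Reactants: 1 2,2-dimethoxyacetaldehyde; 2 methyl 2-(triphenylphosphoranylidene)propanoate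
Product: 3 methyl (E)-4,4-dimethoxy-2-methylbut-2-enoate
Conditions: CH2Cl2/H2O, rt
Reagents that add atoms: none
Why: Wittig olefination with a stabilised ylide should give the (E)-enoate selectively.

Step 2
Reactants: 3 methyl (E)-4,4-dimethoxy-2-methylbut-2-enoate
Product: 4 methyl (E)-2-methyl-4-oxobut-2-enoate
Conditions: Amberlyst-15, acetone/H2O, rt
Reagents that add atoms: water, O
Why: Acid hydrolysis of the dimethyl acetal should free the aldehyde without touching the ester or the (E) geometry.

Step 3
Reactants: 5 (E)-pent-3-en-2-one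
Product: 6 (E)-2-(tert-butyldimethylsilyloxy)penta-1,3-diene
Conditions: TBSOTf, Et3N, CH2Cl2, 0 °C
Reagents that add atoms: tert-butyldimethylsilyl triflate, CC(C)(C)[Si](C)(C)OS(=O)(=O)C(F)(F)F
Why: Soft enolisation of the methyl ketone with silyl triflate and amine should give the cross-conjugated 2-silyloxy diene.

Step 4
Reactants: 4 methyl (E)-2-methyl-4-oxobut-2-enoate; 6 (E)-2-(tert-butyldimethylsilyloxy)penta-1,3-diene
Product: 7 methyl 3-(tert-butyldimethylsilyloxy)-6-formyl-1,5-dimethylcyclohex-3-ene-1-carboxylate (formyl trans to CO2Me; both C5 epimers)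
Conditions: o-tolyl-oxazaborolidine from the appropriate enantiomer of α,α-diphenylprolinol, activated with Tf2NH (20 mol %), CH2Cl2, −78 °C
Reagents that add atoms: none
Why: In this catalytic enantioselective Diels–Alder reaction the CH2 terminus of the 2-silyloxy diene should bond to the β-carbon C4 and the methyl-bearing terminus to C5 (para and ortho rules agree), suprafacial addition to the (E)-dienophile fixes CHO trans to CO2Me, and the formyl-bound chiral Lewis acid shields one face to set the absolute configuration.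

Step 5
Reactants: 7 methyl 3-(tert-butyldimethylsilyloxy)-6-formyl-1,5-dimethylcyclohex-3-ene-1-carboxylate
Product: 8 methyl 6-formyl-1,5-dimethyl-3-oxocyclohex-4-ene-1-carboxylate (formyl trans to CO2Me)
Conditions: Pd(OAc)2 (1.1 equiv), MeCN, rt; used crude
Reagents that add atoms: none
Why: In the Saegusa–Ito oxidation the palladium enolate at C1 can lose only the hydrogen on C10, so both C10 epimers should give the same 3-methyl enone under non-basic conditions that spare the doubly activated C5–H.

Step 6
Reactants: 8 methyl 6-formyl-1,5-dimethyl-3-oxocyclohex-4-ene-1-carboxylate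
Product: 9 methyl 6-(1,3-dioxolan-2-yl)-1,5-dimethyl-3-oxocyclohex-4-ene-1-carboxylate
Conditions: (TMSOCH2)2, TMSOTf (5 mol %), CH2Cl2, −78 °C
Reagents that add atoms: 1,2-bis(trimethylsilyloxy)ethane, C[Si](C)(C)OCCO[Si](C)(C)C
Why: Noyori acetalisation at low temperature should be selective for the aldehyde over the conjugated ketone and too mild to epimerise C5.

Step 7
Reactants: 9 methyl 6-(1,3-dioxolan-2-yl)-1,5-dimethyl-3-oxocyclohex-4-ene-1-carboxylate
Product: 11 methyl 3-allyl-2-(1,3-dioxolan-2-yl)-1,3-dimethyl-5-oxocyclohexane-1-carboxylate (allyl trans to dioxolanyl), via trimethylsilyl enol ether 10 (not isolated)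
Conditions: allylMgBr, CuBr·SMe2, Me3SiCl, THF, −78 °C; then 1 M citric acid
Reagents that add atoms: allylmagnesium bromide, C=CC[Mg]Br
Why: A Lipshutz-type 1,4-addition of allylcopper accelerated by Me3SiCl should create the C10 quaternary centre with allyl entering anti to the adjacent C5 substituent, which places the C10 methyl cis to C6 and cis to the C4 methyl as in the target.

Step 8
Reactants: 11 methyl 3-allyl-2-(1,3-dioxolan-2-yl)-1,3-dimethyl-5-oxocyclohexane-1-carboxylate
Product: 13 methyl 3-allyl-2-(1,3-dioxolan-2-yl)-1,3-dimethylcyclohexane-1-carboxylate, via tosylhydrazone 12 (not isolated)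
Conditions: TsNHNH2, EtOH, 50 °C; then catecholborane, CHCl3, 0 °C; NaOAc·3H2O, 60 °C
Reagents that add atoms: none
Why: Kabalka–Caglioti reduction of the tosylhydrazone should remove the helper carbonyl at C2 while sparing acetal, ester and terminal alkene.

Step 9
Reactants: 13 methyl 3-allyl-2-(1,3-dioxolan-2-yl)-1,3-dimethylcyclohexane-1-carboxylate
Product: 14 methyl 2-(1,3-dioxolan-2-yl)-1,3-dimethyl-3-(2-oxopropyl)cyclohexane-1-carboxylate
Conditions: PdCl2 (10 mol %), CuCl (1 equiv), O2 (1 atm), DMF/H2O 7:1, rt
Reagents that add atoms: water, O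
Why: Tsuji–Wacker oxidation should turn the terminal alkene into the methyl ketone (C8 carbonyl, C7 methyl) with Markovnikov selectivity.

Step 10
Reactants: 14 methyl 2-(1,3-dioxolan-2-yl)-1,3-dimethyl-3-(2-oxopropyl)cyclohexane-1-carboxylate
Product: 17 methyl 1,4a-dimethyl-6-oxo-1,2,3,4,4a,5,6,8a-octahydronaphthalene-1-carboxylate (trans-fused; ester trans to the angular methyl), via keto aldehyde 15 (not isolated), via aldol 16 (not isolated)
Conditions: 1 M HCl, THF, rt; then TsOH·H2O (10 mol %), PhH, 80 °C, Dean–Stark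
Reagents that add atoms: none
Why: Aqueous acid unmasks the C6 aldehyde, the methyl ketone enolises toward C7, C7 adds to C6 to give the aldol, and acid-promoted loss of water gives the conjugated enone. The closest known reaction type is the intramolecular aldol condensation of a 1,5-keto aldehyde, the ring-closing half of a Robinson annulation. Ring B closes in the 6-(enolendo)-exo-trig mode. No stereocentre is created, since the C6 carbinol is erased by dehydration, and the trans ring fusion follows from the trans, diequatorial C5 and C10 substituents already present. The step needs C7 and not C9 to react, which is secured because C9 attack would give a cyclobutane, and it needs C5 to keep its configuration, which the flanking quaternary carbons C4 and C10 and the amine-free acidic medium should ensure. The C8 carbonyl so formed blocks C7 within the enone, leaves C9 as the only α′ site and is later converted into the methylene.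

Step 11
Reactants: 18 (E)-3-methylpent-2-en-4-yn-1-ol
Product: 19 (E)-3-methylpenta-2,4-dien-1-ol
Conditions: H2 (1 atm), Pd on CaCO3 poisoned with Pb(OAc)2 (Lindlar catalyst), quinoline, EtOAc, rt
Reagents that add atoms: none
Why: Lindlar semihydrogenation should reduce only the terminal alkyne and leave the (E)-trisubstituted alkene.

Step 12
Reactants: 19 (E)-3-methylpenta-2,4-dien-1-ol
Product: 20 (E)-5-bromo-3-methylpenta-1,3-diene
Conditions: PBr3, Et2O, −20 °C; used fresh
Reagents that add atoms: phosphorus tribromide, BrP(Br)Br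
Why: PBr3 should convert the primary allylic alcohol into the bromide by SN2 displacement with the (E) geometry retained.

Step 13
Reactants: 17 methyl 1,4a-dimethyl-6-oxo-1,2,3,4,4a,5,6,8a-octahydronaphthalene-1-carboxylate; 20 (E)-5-bromo-3-methylpenta-1,3-diene
Product: 21 methyl 17-nor-8-oxo-9-epi-ent-labda-6,12E,14-trien-18-oate (side chain on C9 trans to the C10 methyl)
Conditions: LDA, THF, −78 °C; then 20, DMPU, −78 to −30 °C
Reagents that add atoms: none
Why: Kinetic deprotonation by LDA can occur only at the α′ carbon C9 because C7 is vinylic, and SN2 alkylation by the allylic bromide (whose two termini would give the same chain) should take place anti to the C10 methyl, so the chain is first installed axial.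

Step 14
Reactants: 21 methyl 17-nor-8-oxo-9-epi-ent-labda-6,12E,14-trien-18-oate
Product: 24 methyl 17-nor-8-oxo-ent-labda-12E,14-dien-18-oate (side chain on C9 equatorial and cis to the C10 methyl), via triethylsilyl enol ether 22 (not isolated), via 9-epi ketone 23 (not isolated)
Conditions: Et3SiH, RhCl(PPh3)3 (2 mol %), PhH, 50 °C; then NaOMe, MeOH, rt
Reagents that add atoms: none
Why: Rhodium-catalysed 1,4-hydrosilylation (Ojima) should reduce the enone without touching the diene, and methoxide then cleaves the silyl enol ether and equilibrates C9 through the enolate toward the epimer with the equatorial side chain, the minor epimer being recycled.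

Step 15
Reactants: 24 methyl 17-nor-8-oxo-ent-labda-12E,14-dien-18-oate
Product: 25 methyl ent-labda-8(17),12E,14-trien-18-oate
Conditions: Ph3PCH3Br, KOtBu, PhMe, 90 °C
Reagents that add atoms: methyltriphenylphosphonium bromide, C[P+](c1ccccc1)(c1ccccc1)c1ccccc1.[Br-]
Why: Wittig methylenation of the hindered ketone at raised temperature should install the exocyclic methylene, and the basic medium can only maintain the favoured C9 configuration.

Step 16
Reactants: 25 methyl ent-labda-8(17),12E,14-trien-18-oate
Product: 26 ent-labda-8(17),12E,14-trien-18-oic acid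
Conditions: LiSPr, HMPA, rt; then 1 M HCl
Reagents that add atoms: none
Why: SN2 demethylation of the hindered methyl ester by thiolate (Bartlett–Johnson) should free the acid before any quinone is present.

Step 17
Reactants: 27 3-methoxy-2-methylphenol
Product: 28 2-methoxy-3-methyl-1,4-benzoquinone
Conditions: (KSO3)2NO, KH2PO4, H2O/acetone, 0 °C
Reagents that add atoms: potassium nitrosodisulfonate (Fremy's salt), [K+].[K+].[O-]S(=O)(=O)N([O])S(=O)(=O)[O-]
Why: Teuber oxidation should convert the para-unsubstituted phenol into the 1,4-benzoquinone.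

Step 18
Reactants: 26 ent-labda-8(17),12E,14-trien-18-oic acid; 28 2-methoxy-3-methyl-1,4-benzoquinone
Product: 31 2-methoxy-3,7-dimethyl-1,4-naphthoquinone bearing at C8 the C11 methylene of the ent-labd-8(17)-en-18-oic acid unit (O-methyl ether of the target), via cycloadduct 29 (not isolated), via dihydronaphthoquinone 30 (not isolated)
Conditions: PhMe, 90 °C, sealed tube, dark; then MnO2 (10 equiv), rt to 60 °C
Reagents that add atoms: none
Why: In this thermal Diels–Alder reaction at the unsubstituted quinone double bond the carbonyl next to C–OMe is the stronger acceptor (the other is a vinylogous ester), so the CH2 terminus of the (E)-diene should bond β to it and C12 should end peri to that carbonyl, and MnO2 then dehydrogenates the adduct to the naphthoquinone, erasing the adduct stereocentres.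

Step 19
Reactants: 31 O-methyl ether of the target
Product: 32 CNP0259461.3, (4S,5S,9R,10S) in labdane numbering
Conditions: 1 M NaOH, MeOH, rt; then 1 M HCl
Reagents that add atoms: sodium hydroxide, [Na+].[OH-]
Why: Addition–elimination of hydroxide at the vinylogous ester carbon of the quinone should replace OMe by OH to give the 2-hydroxy-1,4-naphthoquinone.

**Compound list**

1 | 2,2-dimethoxyacetaldehyde | COC(OC)C=O | starting material
2 | methyl 2-(triphenylphosphoranylidene)propanoate | COC(=O)C(C)=P(c1ccccc1)(c1ccccc1)c1ccccc1 | starting material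
3 | methyl (E)-4,4-dimethoxy-2-methylbut-2-enoate | COC(=O)/C(C)=C/C(OC)OC | intermediate
4 | methyl (E)-2-methyl-4-oxobut-2-enoate | COC(=O)/C(C)=C/C=O | intermediate
5 | (E)-pent-3-en-2-one | C/C=C/C(C)=O | starting material
6 | (E)-2-(tert-butyldimethylsilyloxy)penta-1,3-diene | C=C(O[Si](C)(C)C(C)(C)C)/C=C/C | intermediate
7 | methyl 3-(tert-butyldimethylsilyloxy)-6-formyl-1,5-dimethylcyclohex-3-ene-1-carboxylate, formyl trans to CO2Me, C5 epimers | O=C[C@H]1C(C)C=C(O[Si](C)(C)C(C)(C)C)C[C@]1(C)C(=O)OC | intermediate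
8 | methyl 6-formyl-1,5-dimethyl-3-oxocyclohex-4-ene-1-carboxylate, formyl trans to CO2Me | O=C[C@H]1C(C)=CC(=O)C[C@]1(C)C(=O)OC | intermediate
9 | methyl 6-(1,3-dioxolan-2-yl)-1,5-dimethyl-3-oxocyclohex-4-ene-1-carboxylate | O1CCOC1[C@H]2C(C)=CC(=O)C[C@]2(C)C(=O)OC | intermediate
10 | methyl 5-allyl-6-(1,3-dioxolan-2-yl)-1,5-dimethyl-3-(trimethylsilyloxy)cyclohex-3-ene-1-carboxylate | O1CCOC1[C@H]2[C@@](C)(C=C(O[Si](C)(C)C)C[C@]2(C)C(=O)OC)CC=C | intermediate (not isolated)
11 | methyl 3-allyl-2-(1,3-dioxolan-2-yl)-1,3-dimethyl-5-oxocyclohexane-1-carboxylate | O1CCOC1[C@H]2[C@@](C)(CC(=O)C[C@]2(C)C(=O)OC)CC=C | intermediate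
12 | N-tosylhydrazone of 11 | O1CCOC1[C@H]2[C@@](C)(CC(=NNS(=O)(=O)c3ccc(C)cc3)C[C@]2(C)C(=O)OC)CC=C | intermediate (not isolated)
13 | methyl 3-allyl-2-(1,3-dioxolan-2-yl)-1,3-dimethylcyclohexane-1-carboxylate | O1CCOC1[C@H]2[C@@](C)(CCC[C@]2(C)C(=O)OC)CC=C | intermediate
14 | methyl 2-(1,3-dioxolan-2-yl)-1,3-dimethyl-3-(2-oxopropyl)cyclohexane-1-carboxylate | O1CCOC1[C@H]2[C@@](C)(CCC[C@]2(C)C(=O)OC)CC(C)=O | intermediate
15 | methyl 2-formyl-1,3-dimethyl-3-(2-oxopropyl)cyclohexane-1-carboxylate | O=C[C@H]1[C@@](C)(CCC[C@]1(C)C(=O)OC)CC(C)=O | intermediate (not isolated)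
16 | methyl 8-hydroxy-1,4a-dimethyl-6-oxodecahydronaphthalene-1-carboxylate, trans-fused, carbinol epimers | O=C1CC(O)[C@H]2[C@@](C)(CCC[C@]2(C)C(=O)OC)C1 | intermediate (not isolated)
17 | methyl 1,4a-dimethyl-6-oxo-1,2,3,4,4a,5,6,8a-octahydronaphthalene-1-carboxylate, trans-fused | O=C1C=C[C@H]2[C@@](C)(CCC[C@]2(C)C(=O)OC)C1 | intermediate
18 | (E)-3-methylpent-2-en-4-yn-1-ol | C#C/C(C)=C/CO | starting material
19 | (E)-3-methylpenta-2,4-dien-1-ol | C=C/C(C)=C/CO | intermediate
20 | (E)-5-bromo-3-methylpenta-1,3-diene | C=C/C(C)=C/CBr | intermediate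
21 | methyl 17-nor-8-oxo-9-epi-ent-labda-6,12E,14-trien-18-oate | O=C1C=C[C@H]2[C@@](C)(CCC[C@]2(C)C(=O)OC)[C@H]1C/C=C(/C=C)C | intermediate
22 | triethylsilyl enol ether (C7=C8) of 23 | CC[Si](CC)(CC)OC1=CC[C@H]2[C@@](C)(CCC[C@]2(C)C(=O)OC)[C@H]1C/C=C(/C=C)C | intermediate (not isolated)
23 | methyl 17-nor-8-oxo-9-epi-ent-labda-12E,14-dien-18-oate | O=C1CC[C@H]2[C@@](C)(CCC[C@]2(C)C(=O)OC)[C@H]1C/C=C(/C=C)C | intermediate (not isolated)
24 | methyl 17-nor-8-oxo-ent-labda-12E,14-dien-18-oate | O=C1CC[C@H]2[C@@](C)(CCC[C@]2(C)C(=O)OC)[C@@H]1C/C=C(/C=C)C | intermediate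
25 | methyl ent-labda-8(17),12E,14-trien-18-oate | C=C1CC[C@H]2[C@@](C)(CCC[C@]2(C)C(=O)OC)[C@@H]1C/C=C(/C=C)C | intermediate
26 | ent-labda-8(17),12E,14-trien-18-oic acid | C=C1CC[C@H]2[C@@](C)(CCC[C@]2(C)C(=O)O)[C@@H]1C/C=C(/C=C)C | intermediate
27 | 3-methoxy-2-methylphenol | COc1cccc(O)c1C | starting material
28 | 2-methoxy-3-methyl-1,4-benzoquinone | COC1=C(C)C(=O)C=CC1=O | intermediate
29 | 4a,5,8,8a-tetrahydro cycloadduct of 26 and 28 | C=C1CC[C@H]2[C@@](C)(CCC[C@]2(C)C(=O)O)[C@@H]1CC1C(C)=CCC2C1C(=O)C(OC)=C(C)C2=O | intermediate (not isolated)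
30 | 5,8-dihydro-1,4-naphthoquinone from 29 | C=C1CC[C@H]2[C@@](C)(CCC[C@]2(C)C(=O)O)[C@@H]1CC1C(C)=CCC2=C1C(=O)C(OC)=C(C)C2=O | intermediate (not isolated)
31 | O-methyl ether of the target | C=C1CC[C@H]2[C@@](C)(CCC[C@]2(C)C(=O)O)[C@@H]1Cc1c(C)ccc2c1C(=O)C(OC)=C(C)C2=O | intermediate
32 | CNP0259461.3 | C=C1CC[C@H]2[C@@](C)(CCC[C@]2(C)C(=O)O)[C@@H]1Cc1c(C)ccc2c1C(=O)C(O)=C(C)C2=O | target

**Step count and risks**

Total step count: 19. Longest linear sequence: 15 (steps 1, 2, 4–10, 13–16, 18, 19). Steps 3, 11–12 and 17 are side branches.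

Three steps most likely to fail:

Step 7. The allylcopper reagent may add 1,2 to the hindered β,β-disubstituted enone or fail to convert it. The fallback sets out from 8 and uses a Hosomi–Sakurai addition, with the aldehyde carried at the alcohol oxidation level. NaBH(OAc)3 (PhH, 80 °C) reduces only the aldehyde to methyl 6-(hydroxymethyl)-1,5-dimethyl-3-oxocyclohex-4-ene-1-carboxylate F1, which is silylated at once (TBDPSCl, imidazole) to its silyl ether F2. AllylSiMe3 with TiCl4 (CH2Cl2, −78 °C) gives the allyl ketone F3, again anti to the C5 substituent. The ketone is removed as in step 8 through the tosylhydrazone F4 to the allyl compound F5, and Wacker oxidation as in step 9 gives the methyl ketone F6. HF·pyridine frees the keto alcohol F7, and Dess–Martin periodinane gives 15, which rejoins the route at the second stage of step 10.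

Step 4. The catalyst may discriminate poorly between the faces of the β,β-disubstituted enal, or its acidity may strip the silyl group from the diene before cycloaddition. The fallback sets out from 4 and 6, which combine without catalyst (PhMe, 80 °C) to racemic 7. The racemic series is carried through steps 5–16, and racemic 26 is resolved by crystallisation of its 1-phenylethylammonium salt F8 (the amine enantiomer is chosen so that the salt of the drawn acid crystallises). Acidification with 1 M HCl comes back to the route at enantiopure 26.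

Step 18. The methyl on C13 opposes the directing effect of the C11 substituent on the diene, so the regioselectivity of the cycloaddition may erode. The fallback sets out from 26 and 28 and moves the control to chelation. Compound 28 is hydrolysed (1 M NaOH, then HCl) to 2-hydroxy-3-methyl-1,4-benzoquinone F9. Cycloaddition with 26 in the presence of Eu(fod)3, which binds the 2-hydroxy and 1-carbonyl oxygens and so strengthens the polarisation of the dienophile, gives the adduct F10. MnO2 takes F10 through the dihydronaphthoquinone F11 to 32, so the route is rejoined at the target and step 19 falls away.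

Further compounds
F1 | step 7 | methyl 6-(hydroxymethyl)-1,5-dimethyl-3-oxocyclohex-4-ene-1-carboxylate | OC[C@H]1C(C)=CC(=O)C[C@]1(C)C(=O)OC
F2 | step 7 | tert-butyldiphenylsilyl ether of F1 | CC(C)(C)[Si](c1ccccc1)(c1ccccc1)OC[C@H]2C(C)=CC(=O)C[C@]2(C)C(=O)OC
F3 | step 7 | methyl 3-allyl-2-(tert-butyldiphenylsilyloxymethyl)-1,3-dimethyl-5-oxocyclohexane-1-carboxylate | CC(C)(C)[Si](c1ccccc1)(c1ccccc1)OC[C@H]2[C@@](C)(CC(=O)C[C@]2(C)C(=O)OC)CC=C
F4 | step 7 | N-tosylhydrazone of F3 | CC(C)(C)[Si](c1ccccc1)(c1ccccc1)OC[C@H]2[C@@](C)(CC(=NNS(=O)(=O)c3ccc(C)cc3)C[C@]2(C)C(=O)OC)CC=C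
F5 | step 7 | methyl 3-allyl-2-(tert-butyldiphenylsilyloxymethyl)-1,3-dimethylcyclohexane-1-carboxylate | CC(C)(C)[Si](c1ccccc1)(c1ccccc1)OC[C@H]2[C@@](C)(CCC[C@]2(C)C(=O)OC)CC=C
F6 | step 7 | methyl 2-(tert-butyldiphenylsilyloxymethyl)-1,3-dimethyl-3-(2-oxopropyl)cyclohexane-1-carboxylate | CC(C)(C)[Si](c1ccccc1)(c1ccccc1)OC[C@H]2[C@@](C)(CCC[C@]2(C)C(=O)OC)CC(C)=O
F7 | step 7 | methyl 2-(hydroxymethyl)-1,3-dimethyl-3-(2-oxopropyl)cyclohexane-1-carboxylate | OC[C@H]1[C@@](C)(CCC[C@]1(C)C(=O)OC)CC(C)=O
F8 | step 4 | 1-phenylethylammonium salt of 26 (the amine, a single enantiomer, is written without its stereodescriptor) | C=C1CC[C@H]2[C@@](C)(CCC[C@]2(C)C(=O)[O-])[C@@H]1C/C=C(/C=C)C.CC([NH3+])c1ccccc1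
F9 | step 18 | 2-hydroxy-3-methyl-1,4-benzoquinone | OC1=C(C)C(=O)C=CC1=O
F10 | step 18 | 4a,5,8,8a-tetrahydro cycloadduct of 26 and F9 | C=C1CC[C@H]2[C@@](C)(CCC[C@]2(C)C(=O)O)[C@@H]1CC1C(C)=CCC2C1C(=O)C(O)=C(C)C2=O
F11 | step 18 | 5,8-dihydro-1,4-naphthoquinone from F10 | C=C1CC[C@H]2[C@@](C)(CCC[C@]2(C)C(=O)O)[C@@H]1CC1C(C)=CCC2=C1C(=O)C(O)=C(C)C2=O
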